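**Retrosynthetic overview**

1. Numbering: ring A = C1 (CH carrying the side chain)–C2–C3–C4 (CH–CH3)–C5 (spiro); ring B = C5–C6–C7=C8(CH3)–C9(OH)–C10; side chain C11(CH3)–C12–C13–C14–C15(CH3)–C16–OAc. The plan rests on ring B: its two CH2 groups C6 and C10 both sit on the spiro carbon C5, so at the enone level C5/C6/C10 can be a cyclopropane and the carbonyl carbon C9 can be carbon monoxide.
2. Target 27 ⇐ reduction at C9, acetylation at C16, desilylation ⇐ spiro enone 24 ⇐ carbonylative (5+1) ring expansion of spiro vinylcyclopropane 21 with CO 22 (forms C9–C10 and C8–C9, closes ring B).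
3. 21 ⇐ C12–C13 coupling of tosylate 12 with the Grignard reagent of bromide 19 (C14–C16 from Roche ester 13, C13 from formaldehyde).
4. 12 ⇐ cyclopropane lactone 9 ⇐ intramolecular cyclopropanation of the C5=C10 methylene by a diazoacetate hung on the C12 oxygen (forms C5–C6 and C6–C10; the tether, not sterics, fixes C5) ⇐ methylene alcohol 6 ⇐ nepetalactone 1 (ring A with C1 and C4 from the chiral pool; hydrogenation sets C11).
5. Ring order: ring A (purchased), cyclopropane (step 6), ring B (step 16).

Key step: step 16

Remark: (4aS,7S,7aR)-nepetalactone (from catnip oil) is taken as purchasable, and in step 16 the CO gas 22 is taken as the source of C9, Fe(CO)5 being regenerated under the CO atmosphere.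

**Route**

Step 1
Reactants: 1 (4aS,7S,7aR)-nepetalactone
Product: 2 (4S,4aR,7S,7aR)-dihydronepetalactone
Conditions: H2 (1 atm), Pd on SrCO3 (5 wt %), EtOH, rt
Reagents that add atoms: none
Why: Heterogeneous hydrogenation of the enol ether C=C of the cis-fused bicycle should deliver hydrogen from the convex face (the side of H-4a and H-7a), which sets C11 (lactone C4, S) with its methyl group on the concave side, and the minor C4 epimer is removed by chromatography.

Step 2
Reactants: 2 (4S,4aR,7S,7aR)-dihydronepetalactone
Product: 3 (4S,4aR,7S,7aR)-dihydronepetalactol (lactol, both anomers)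
Conditions: i-Bu2AlH (1.1 equiv), CH2Cl2, −78 °C; aq sodium potassium tartrate
Reagents that add atoms: none
Why: Partial reduction of a δ-lactone with i-Bu2AlH at −78 °C stops at the lactol because the aluminium hemiacetal survives until work-up, and the new anomeric centre is lost again in step 3.

Step 3
Reactants: 3 (4S,4aR,7S,7aR)-dihydronepetalactol
Product: 4 amino alcohol (ring A with CH(CH3)CH2OH on C1, CH2NMe2 (C10) on C5 and CH3 on C4, configurations as in 2)
Conditions: Me2NH (2 M in THF), NaBH(OAc)3, AcOH, ClCH2CH2Cl, rt
Reagents that add atoms: dimethylamine, CNC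
Why: Reductive amination of the open hydroxy aldehyde form of the lactol with NaBH(OAc)3 turns C10 into CH2NMe2 and leaves the C12 hydroxyl free, so the two ends of the former lactone are told apart without protecting groups, and any epimerisation at C5 is harmless because C5 becomes sp2 in step 4.

Step 4
Reactants: 4 amino alcohol
Product: 6 (2S)-2-[(1R,3S)-3-methyl-2-methylidenecyclopentyl]propan-1-ol, via amine N-oxide 5 (not isolated)
Conditions: m-CPBA, CH2Cl2, 0 °C; filtration through basic Al2O3; then toluene, 110 °C
Reagents that add atoms: none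
Why: Cope elimination, in which the amine oxide undergoes thermal syn elimination through a five-membered transition state, and since C5–H is the only β-hydrogen the exocyclic C5=C10 methylene is the only possible alkene.

Step 5
Reactants: 6 (2S)-2-[(1R,3S)-3-methyl-2-methylidenecyclopentyl]propan-1-ol
Product: 8 (2S)-2-[(1R,3S)-3-methyl-2-methylidenecyclopentyl]propyl diazoacetate, via ester tosylhydrazone 7 (not isolated)
Conditions: TsNHN=CHCOCl (1.3 equiv), PhNMe2, CH2Cl2, 0 °C; then Et3N (3 equiv), 0 °C → rt
Reagents that add atoms: glyoxylic acid chloride p-toluenesulfonylhydrazone, Cc1ccc(cc1)S(=O)(=O)NN=CC(Cl)=O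
Why: O-Acylation of the primary C12 alcohol by the acid chloride followed by triethylamine-induced loss of p-toluenesulfinate from the tosylhydrazone (a Bamford–Stevens-type elimination) is a standard one-flask preparation of diazoacetates and leaves the alkene untouched.

Step 6
Reactants: 8 (2S)-2-[(1R,3S)-3-methyl-2-methylidenecyclopentyl]propyl diazoacetate
Product: 9 spiro cyclopropane lactone (seven-membered lactone O–C12–C11–C1–C5–C6–C7(=O), cis-fused to ring A at C1–C5 and to the cyclopropane C5–C6–C10 at C5–C6; C6 on the face of the C1 side chain, C10 on the face of the C4 methyl)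
Conditions: [Cu(MeCN)4]PF6 (5 mol %), CH2Cl2, reflux, slow addition of 8 (syringe pump, high dilution)
Reagents that add atoms: none
Why: Intramolecular copper-carbenoid cyclopropanation, chosen because the trans C1 and C4 substituents make the two faces of an exocyclic alkene at C5 almost equivalent, so C5 is set by the tether instead of by sterics, the carbenoid carbon C6 being held through C7(=O)–O–C12–C11 on the face of the C1 side chain so that it adds there to C5=C10 and gives the cis-fused seven-membered lactone with C6 on the side-chain face, C10 on the C4-methyl face and C7 cis to C1 on the cyclopropane, while a copper rather than a rhodium carbenoid is used to hold back insertion into the C11–H bond.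

Step 7
Reactants: 9 spiro cyclopropane lactone
Product: 10 hydroxy aldehyde (CHO (C7) on cyclopropane carbon C6, C12–OH free; in equilibrium with its seven-membered lactol)
Conditions: i-Bu2AlH (1.1 equiv), CH2Cl2, −78 °C; aq sodium potassium tartrate
Reagents that add atoms: none
Why: i-Bu2AlH at −78 °C reduces the lactone only to the aldehyde oxidation level, which gives the cyclopropanecarbaldehyde (C7) and at the same time sets the C12 hydroxyl free for the later chain coupling.

Step 8
Reactants: 10 hydroxy aldehyde
Product: 11 vinylcyclopropane alcohol ((E)-prop-1-enyl on C6, C12–OH)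
Conditions: 5-(ethylsulfonyl)-1-phenyl-1H-tetrazole, KN(SiMe3)2 (2.2 equiv), DME, −60 °C → rt
Reagents that add atoms: 5-(ethylsulfonyl)-1-phenyl-1H-tetrazole, CCS(=O)(=O)c1nnnn1-c1ccccc1
Why: Julia–Kocienski olefination with the 1-phenyltetrazolyl ethyl sulfone and a potassium base in DME is the E-selective variant and tolerates the free hydroxyl once it is deprotonated by the extra base, so the (E)-prop-1-enyl group (C7=C8 and the C8 methyl) should form, and a minor Z isomer would converge in step 16.

Step 9
Reactants: 11 vinylcyclopropane alcohol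
Product: 12 tosylate of 11 (C12–OTs)
Conditions: TsCl, pyridine, DMAP (cat), CH2Cl2, 0 °C → rt
Reagents that add atoms: p-toluenesulfonyl chloride, Cc1ccc(cc1)S(Cl)(=O)=O
Why: Sulfonylation of the unhindered primary alcohol with TsCl and pyridine is routine and leaves the vinylcyclopropane untouched.

Step 10
Reactants: 13 methyl (R)-3-hydroxy-2-methylpropanoate
Product: 14 methyl (R)-3-(tert-butyldimethylsilyloxy)-2-methylpropanoate
Conditions: TBSCl, imidazole, CH2Cl2, rt
Reagents that add atoms: tert-butyldimethylsilyl chloride, CC(C)(C)[Si](C)(C)Cl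
Why: Silylation of the primary alcohol with TBSCl and imidazole is routine and the C15 stereocentre is not involved.

Step 11
Reactants: 14 methyl (R)-3-(tert-butyldimethylsilyloxy)-2-methylpropanoate
Product: 15 (S)-3-(tert-butyldimethylsilyloxy)-2-methylpropan-1-ol
Conditions: i-Bu2AlH (2.2 equiv), CH2Cl2, −78 → 0 °C; aq sodium potassium tartrate
Reagents that add atoms: none
Why: Two hydride equivalents of i-Bu2AlH reduce the ester to the primary alcohol without a free aldehyde being exposed to base, so the α-stereocentre (C15) is not epimerised.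

Step 12
Reactants: 15 (S)-3-(tert-butyldimethylsilyloxy)-2-methylpropan-1-ol
Product: 16 (R)-(3-bromo-2-methylpropoxy)(tert-butyl)dimethylsilane
Conditions: CBr4, PPh3, CH2Cl2, 0 °C
Reagents that add atoms: carbon tetrabromide, BrC(Br)(Br)Br
Why: Appel reaction, in which the primary alcohol is converted to the bromide by SN2 displacement of the oxyphosphonium leaving group at a carbon that is not stereogenic.

Step 13
Reactants: 16 (R)-(3-bromo-2-methylpropoxy)(tert-butyl)dimethylsilane
Product: 18 (S)-4-(tert-butyldimethylsilyloxy)-3-methylbutan-1-ol, via Grignard reagent 17 (not isolated)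
Conditions: Mg, THF, 40 °C; then (CH2O)n, 0 °C → rt; aq NH4Cl
Reagents that add atoms: paraformaldehyde (as formaldehyde), C=O
Why: Addition of the primary Grignard reagent to formaldehyde is the classical one-carbon homologation and adds C13 as a primary alcohol without touching C15.

Step 14
Reactants: 18 (S)-4-(tert-butyldimethylsilyloxy)-3-methylbutan-1-ol
Product: 19 (S)-(4-bromo-2-methylbutoxy)(tert-butyl)dimethylsilane
Conditions: CBr4, PPh3, CH2Cl2, 0 °C
Reagents that add atoms: carbon tetrabromide, BrC(Br)(Br)Br
Why: Appel reaction as in step 12, again at a primary carbon remote from the stereocentre.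

Step 15
Reactants: 12 tosylate of 11; 19 (S)-(4-bromo-2-methylbutoxy)(tert-butyl)dimethylsilane
Product: 21 spiro vinylcyclopropane silyl ether (TBSO–C16 to C11 chain on C1; cyclopropane C5/C6/C10; (E)-prop-1-enyl on C6), via Grignard reagent 20 (not isolated)
Conditions: 19, Mg, THF, 40 °C; then 12, Li2CuCl4 (5 mol %), THF, −78 °C → rt
Reagents that add atoms: none
Why: Copper-catalysed sp3–sp3 cross-coupling of a primary Grignard reagent with a primary tosylate (Kochi-type coupling with Li2CuCl4) forms C12–C13 by substitution at the β-branched but primary C12, and the silyl ether, the cyclopropane and the isolated alkene are inert to the reagent.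

Step 16
Reactants: 21 spiro vinylcyclopropane silyl ether; 22 carbon monoxide
Product: 24 (1R,4S,5S)-1-[(2R,6S)-7-(tert-butyldimethylsilyloxy)-6-methylheptan-2-yl]-4,8-dimethylspiro[4.5]dec-7-en-9-one, via deconjugated enone 23 (not isolated)
Conditions: Fe(CO)5 (1.5 equiv), CO (1 atm), hν (Hg lamp, Pyrex), i-PrOH, rt; then DBU, CH2Cl2, rt
Reagents that add atoms: none
Why: Light frees a coordination site on Fe(CO)5, the Fe(CO)4 fragment binds the propenyl double bond and inserts into the adjacent cyclopropane bond C6–C10 to give a σ-alkyl (C10) π-allyl (C6–C7–C8) tricarbonyliron metallacycle, CO inserts into the Fe–C10 bond, and reductive elimination joins the acyl carbon C9 to the allyl terminus C8. The closest known reaction type is the iron-mediated (or rhodium-catalysed) carbonylative (5+1) ring expansion of alkenylcyclopropanes to cyclohexenones. Ring B is closed by that acyl–allyl reductive elimination (C9–C10 and C8–C9 formed, C6–C10 broken), which first gives the deconjugated enone 23, and DBU then moves the C6=C7 double bond to C7=C8 through the dienolate. No lasting stereocentre is formed (C8 of 23 becomes sp2 in 24), and C5, which is not touched, keeps the configuration set in step 6. The step needs insertion into C6–C10 and not into C5–C6, and the substrate secures this because C5 is quaternary and flanked by two branched ring carbons whereas C10 is an open CH2, and because the C10–Fe alkyl has no β-hydrogen (C5 is quaternary) so that diene formation cannot compete.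

Step 17
Reactants: 24 silyl ether enone
Product: 25 (1R,4S,5S)-1-[(2R,6S)-7-hydroxy-6-methylheptan-2-yl]-4,8-dimethylspiro[4.5]dec-7-en-9-one
Conditions: HF·pyridine, THF, 0 °C → rt
Reagents that add atoms: none
Why: Fluoride cleaves the primary silyl ether, and buffered HF·pyridine is chosen over basic fluoride sources so that the enone is not exposed to base.

Step 18
Reactants: 25 hydroxy enone
Product: 26 (2S,6R)-6-[(1R,4S,5S)-4,8-dimethyl-9-oxospiro[4.5]dec-7-en-1-yl]-2-methylheptyl acetate
Conditions: Ac2O, pyridine, DMAP (cat), CH2Cl2, rt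
Reagents that add atoms: acetic anhydride, CC(=O)OC(C)=O
Why: DMAP-catalysed acetylation of the primary alcohol with acetic anhydride is routine and does not affect the enone.

Step 19
Reactants: 26 acetoxy enone
Product: 27 (2S,6R)-6-[(1R,4S,5S,9S)-9-hydroxy-4,8-dimethylspiro[4.5]dec-7-en-1-yl]-2-methylheptyl acetate (target)
Conditions: (R)-2-methyl-CBS-oxazaborolidine (0.2 equiv), BH3·SMe2, THF, −20 °C; MeOH
Reagents that add atoms: none
Why: Corey–Bakshi–Shibata reduction, in which the (R)-oxazaborolidine binds the ketone anti to its larger flank, the methyl-substituted alkene carbon C8, and delivers hydride from borane to the face that gives the (9S) allylic alcohol by 1,2-reduction under catalyst control, while the acetate is not reduced at −20 °C.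

**Compound list**

1 | (4aS,7S,7aR)-nepetalactone | O1C=C(C)[C@H]2CC[C@H](C)[C@H]2C1=O | starting material
2 | (4S,4aR,7S,7aR)-dihydronepetalactone | O1C[C@@H](C)[C@H]2CC[C@H](C)[C@H]2C1=O | intermediate
3 | (4S,4aR,7S,7aR)-dihydronepetalactol (both anomers) | O1C[C@@H](C)[C@H]2CC[C@H](C)[C@H]2C1O | intermediate
4 | amino alcohol (CH2NMe2 on C5, CH(CH3)CH2OH on C1, CH3 on C4) | OC[C@@H](C)[C@H]1CC[C@H](C)[C@H]1CN(C)C | intermediate
5 | N-oxide of 4 | OC[C@@H](C)[C@H]1CC[C@H](C)[C@H]1C[N+](C)(C)[O-] | intermediate
6 | (2S)-2-[(1R,3S)-3-methyl-2-methylidenecyclopentyl]propan-1-ol | OC[C@@H](C)[C@H]1CC[C@H](C)C1=C | intermediate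
7 | (2S)-2-[(1R,3S)-3-methyl-2-methylidenecyclopentyl]propyl (2-tosylhydrazono)acetate | Cc1ccc(cc1)S(=O)(=O)NN=CC(=O)OC[C@@H](C)[C@H]1CC[C@H](C)C1=C | intermediate
8 | (2S)-2-[(1R,3S)-3-methyl-2-methylidenecyclopentyl]propyl diazoacetate | [N-]=[N+]=CC(=O)OC[C@@H](C)[C@H]1CC[C@H](C)C1=C | intermediate
9 | spiro cyclopropane lactone (C6 on the side-chain face, C10 on the C4-methyl face) | O=C1OC[C@@H](C)[C@H]2CC[C@H](C)[C@]23C[C@H]13 | intermediate
10 | hydroxy aldehyde (CHO on C6, C12–OH; open form of the lactol) | OC[C@@H](C)[C@H]1CC[C@H](C)[C@]12C[C@@H]2C=O | intermediate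
11 | vinylcyclopropane alcohol ((E)-prop-1-enyl on C6) | OC[C@@H](C)[C@H]1CC[C@H](C)[C@]12C[C@@H]2/C=C/C | intermediate
12 | tosylate of 11 | Cc1ccc(cc1)S(=O)(=O)OC[C@@H](C)[C@H]1CC[C@H](C)[C@]12C[C@@H]2/C=C/C | intermediate
13 | methyl (R)-3-hydroxy-2-methylpropanoate | COC(=O)[C@H](C)CO | starting material
14 | methyl (R)-3-(tert-butyldimethylsilyloxy)-2-methylpropanoate | COC(=O)[C@H](C)CO[Si](C)(C)C(C)(C)C | intermediate
15 | (S)-3-(tert-butyldimethylsilyloxy)-2-methylpropan-1-ol | OC[C@H](C)CO[Si](C)(C)C(C)(C)C | intermediate
16 | (R)-(3-bromo-2-methylpropoxy)(tert-butyl)dimethylsilane | BrC[C@H](C)CO[Si](C)(C)C(C)(C)C | intermediate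
17 | Grignard reagent of 16 | Br[Mg]C[C@H](C)CO[Si](C)(C)C(C)(C)C | intermediate
18 | (S)-4-(tert-butyldimethylsilyloxy)-3-methylbutan-1-ol | OCC[C@H](C)CO[Si](C)(C)C(C)(C)C | intermediate
19 | (S)-(4-bromo-2-methylbutoxy)(tert-butyl)dimethylsilane | BrCC[C@H](C)CO[Si](C)(C)C(C)(C)C | intermediate
20 | Grignard reagent of 19 | Br[Mg]CC[C@H](C)CO[Si](C)(C)C(C)(C)C | intermediate
21 | spiro vinylcyclopropane silyl ether (key-step precursor) | CC(C)(C)[Si](C)(C)OC[C@@H](C)CCC[C@@H](C)[C@H]1CC[C@H](C)[C@]12C[C@@H]2/C=C/C | intermediate
22 | carbon monoxide | [C-]#[O+] | starting material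
23 | deconjugated enone (C6=C7, C8 epimers) | CC(C)(C)[Si](C)(C)OC[C@@H](C)CCC[C@@H](C)[C@H]1CC[C@H](C)[C@@]12C=CC(C)C(=O)C2 | intermediate
24 | (1R,4S,5S)-1-[(2R,6S)-7-(tert-butyldimethylsilyloxy)-6-methylheptan-2-yl]-4,8-dimethylspiro[4.5]dec-7-en-9-one | CC(C)(C)[Si](C)(C)OC[C@@H](C)CCC[C@@H](C)[C@H]1CC[C@H](C)[C@@]12CC=C(C)C(=O)C2 | intermediate
25 | (1R,4S,5S)-1-[(2R,6S)-7-hydroxy-6-methylheptan-2-yl]-4,8-dimethylspiro[4.5]dec-7-en-9-one | OC[C@@H](C)CCC[C@@H](C)[C@H]1CC[C@H](C)[C@@]12CC=C(C)C(=O)C2 | intermediate
26 | (2S,6R)-6-[(1R,4S,5S)-4,8-dimethyl-9-oxospiro[4.5]dec-7-en-1-yl]-2-methylheptyl acetate | CC(=O)OC[C@@H](C)CCC[C@@H](C)[C@H]1CC[C@H](C)[C@@]12CC=C(C)C(=O)C2 | intermediate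
27 | (2S,6R)-6-[(1R,4S,5S,9S)-9-hydroxy-4,8-dimethylspiro[4.5]dec-7-en-1-yl]-2-methylheptyl acetate | CC(=O)OC[C@@H](C)CCC[C@@H](C)[C@H]1CC[C@H](C)[C@@]12CC=C(C)[C@@H](O)C2 | target

**Step count and risks**

Total step count: 19. Longest linear sequence: 14 steps (steps 1–9 and 15–19, from nepetalactone).

The three steps most likely to fail:

1. Step 16 (key step). The iron fragment may bind the 1,2-disubstituted propenyl group too weakly for ring opening next to the crowded spiro centre, or insertion into the C5–C6 bond may compete with the wanted insertion into C6–C10. The fallback sets out from 21 and returns at 24. Ethenolysis (ethene, second-generation Hoveyda–Grubbs catalyst, CH2Cl2, 40 °C) should trim the propenyl group to a vinyl group and give the vinyl spiro cyclopropane F1. Its unhindered terminal alkene should then undergo thermal carbonylation with [Rh(CO)2Cl]2 (5 mol %) under CO (1 atm) in toluene at 80 °C to give the deconjugated C8-unsubstituted enone F2. DBU should move this into conjugation as the C8-unsubstituted conjugated enone F3. α-Iodination (I2, pyridine, CH2Cl2) should give the C8 iodo enone F4, and Suzuki–Miyaura coupling with methylboronic acid (Pd(dppf)Cl2, K3PO4, dioxane–H2O, 80 °C) should place the methyl group on C8 and give 24.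

2. Step 6. The carbenoid may dimerise, insert into the C11–H bond (γ-lactone), or add to the other face of the methylene group (trans-fused lactone, wrong C5). The fallback sets out from 6 and returns at 9. Acylation with acryloyl chloride and Et3N (CH2Cl2, 0 °C) should give the acrylate F5. Ring-closing metathesis (second-generation Hoveyda–Grubbs catalyst, toluene, 80 °C) should close the seven-membered α,β-unsaturated lactone F6 with loss of ethene, which fixes C6 and C7 on the C1 side of the new C5=C6 bond (the former methylene carbon is lost). Corey–Chaykovsky cyclopropanation (Me3S(O)I, NaH, DMSO, 50 °C) should then add the CH2 group that becomes C10 to C5 on the face away from the lactone bridge and close onto C6, giving 9.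

3. Step 19. Facial discrimination may be weak, because for the catalyst the C10 methylene next to the quaternary C5 is not much smaller than the methyl-bearing alkene flank, so a mixture of C9 epimers may form. The fallback sets out from 26 and returns at 27. Luche reduction (NaBH4, CeCl3·7H2O, MeOH, −78 °C) under substrate control should give 27 together with the (9R) epimer F7. After chromatographic separation, F7 is oxidised back to 26 with MnO2 (CH2Cl2, rt) and put through the reduction again.

Further compounds
F1 | step 16 | vinyl spiro cyclopropane (vinyl in place of propenyl on C6 of 21) | CC(C)(C)[Si](C)(C)OC[C@@H](C)CCC[C@@H](C)[C@H]1CC[C@H](C)[C@]12C[C@@H]2C=C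
F2 | step 16 | deconjugated C8-unsubstituted enone (C6=C7, C9 ketone) | CC(C)(C)[Si](C)(C)OC[C@@H](C)CCC[C@@H](C)[C@H]1CC[C@H](C)[C@@]12C=CCC(=O)C2
F3 | step 16 | C8-unsubstituted conjugated enone (C7=C8, C9 ketone) | CC(C)(C)[Si](C)(C)OC[C@@H](C)CCC[C@@H](C)[C@H]1CC[C@H](C)[C@@]12CC=CC(=O)C2
F4 | step 16 | C8 iodo enone | CC(C)(C)[Si](C)(C)OC[C@@H](C)CCC[C@@H](C)[C@H]1CC[C@H](C)[C@@]12CC=C(I)C(=O)C2
F5 | step 6 | (2S)-2-[(1R,3S)-3-methyl-2-methylidenecyclopentyl]propyl acrylate | C=CC(=O)OC[C@@H](C)[C@H]1CC[C@H](C)C1=C
F6 | step 6 | seven-membered α,β-unsaturated lactone (O–C12–C11–C1–C5=C6–C7(=O)) | O=C1OC[C@@H](C)[C@H]2CC[C@H](C)C2=C1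
F7 | step 19 | (9R) epimer of 27 | CC(=O)OC[C@@H](C)CCC[C@@H](C)[C@H]1CC[C@H](C)[C@@]12CC=C(C)[C@H](O)C2
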